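**Retrosynthetic overview**

1. Feature: the oxolane ring has a twofold axis through O1 and the midpoint of the C3–C4 bond. C2 and C5 (both S) carry the same 4-hydroxy-3,5-dimethoxyphenyl group, trans across O1; C3 and C4 (both R) carry CH2OH, and all neighbours are trans.
2. The two CH2OH groups go back to an all-trans 3,4-diester (LiAlH4), this to its 3,4-cis epimer (NaOMe), and that to syn bis-methoxycarbonylation of the C3=C4 alkene of a trans-2,5-diaryl-2,5-dihydrofuran.
3. Key disconnection: the C2–aryl and C5–aryl bonds of that dihydrofuran are both cut, back to 2,3-dihydrofuran and two molecules of one aryl triflate, joined by a double asymmetric Heck arylation with Pd(OAc)2/(S)-BINAP.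
4. The triflate comes from syringaldehyde by O-benzylation, Baeyer–Villiger oxidation with formate cleavage, and triflation; the benzyl ethers are removed last by hydrogenolysis.
5. Ring order: the only ring of the core, the oxolane, is bought as 2,3-dihydrofuran; no ring is formed in the route.

Key step: step 4

Assumption: the sense of induction follows the usual behaviour of palladium–BINAP with 2,3-dihydrofuran, where (R)-BINAP leads to (R)-2-aryl-2,3-dihydrofurans; (S)-BINAP is therefore used for (S)-7 and (2S,5S)-8, and the ligand enantiomer would be exchanged if triflate 5 responded in the opposite sense.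
Assumption: simple reagents (benzyl bromide, mCPBA, Tf2O, CO, methanol) are treated as reagents and carry no compound number.

**Route**

Step 1
Reactants: 1 syringaldehyde (4-hydroxy-3,5-dimethoxybenzaldehyde)
Product: 2 4-(benzyloxy)-3,5-dimethoxybenzaldehyde
Conditions: BnBr, K2CO3, DMF, 60 °C
Reagents that add atoms: benzyl bromide, BrCc1ccccc1
Why: Williamson ether synthesis; the phenoxide is alkylated by the reactive benzylic bromide even between two methoxy groups, and the aldehyde is untouched.

Step 2
Reactants: 2 4-(benzyloxy)-3,5-dimethoxybenzaldehyde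
Product: 4 4-(benzyloxy)-3,5-dimethoxyphenol, via aryl formate 3 (not isolated)
Conditions: mCPBA, CH2Cl2, 0 °C to rt; aq. NaHCO3 wash; then Et3N (cat.), MeOH, rt
Reagents that add atoms: mCPBA, O=C(OO)c1cccc(Cl)c1
Why: Baeyer–Villiger (Dakin-type) oxidation in which the electron-rich aryl group migrates in preference to hydrogen, followed by base-catalysed methanolysis of the labile aryl formate.

Step 3
Reactants: 4 4-(benzyloxy)-3,5-dimethoxyphenol
Product: 5 4-(benzyloxy)-3,5-dimethoxyphenyl trifluoromethanesulfonate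
Conditions: Tf2O, pyridine, CH2Cl2, 0 °C
Reagents that add atoms: trifluoromethanesulfonic anhydride, O=S(=O)(OS(=O)(=O)C(F)(F)F)C(F)(F)F
Why: O-sulfonylation of an unhindered phenol (both ortho positions carry hydrogen), giving the aryl triflate needed for the cationic Heck pathway.

Step 4
Reactants: 5 4-(benzyloxy)-3,5-dimethoxyphenyl trifluoromethanesulfonate (2.3 equiv); 6 2,3-dihydrofuran (1 equiv)
Product: 8 (2S,5S)-2,5-bis[4-(benzyloxy)-3,5-dimethoxyphenyl]-2,5-dihydrofuran, via monoaryl dihydrofuran 7 (not isolated)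
Conditions: Pd(OAc)2 (5 mol %), (S)-BINAP (10 mol %), 1,8-bis(dimethylamino)naphthalene (3 equiv), benzene, 40 °C then 60 °C
Reagents that add atoms: none
Why: Asymmetric Mizoroki–Heck arylation under cationic conditions: oxidative addition of 5 to zerovalent palladium–(S)-BINAP gives an arylpalladium cation that inserts the enol ether of 6 with aryl delivered to the oxygen-bearing carbon, and syn β-hydride elimination, re-insertion and a second elimination release the enol ether 7. A second arylpalladium cation then adds to C5 of 7 on the face opposite the C2 aryl group; the only syn β-hydrogen of the resulting C4–palladium species lies on C3, so elimination gives the C3=C4 alkene of 8. The closest known reaction type is the palladium–BINAP arylation of 2,3-dihydrofuran with aryl triflates, including further arylation of 2-aryl-2,3-dihydrofurans to trans-2,5-diaryl-2,5-dihydrofurans; no ring closes in this step, the oxolane ring being that of 6. Both new stereocentres (C2 and C5, each S) are set by the (S)-BINAP ligand on palladium, and at C5 the catalyst preference is reinforced by approach anti to the existing aryl group, which secures the trans relationship. The step needs regioselectivity for the carbon next to oxygen, secured by the polarisation of the enol ether towards cationic palladium, and it needs hydride migration to stop at the 2,5-dihydrofuran stage, which the hindered diaryl alkene and the amine base should favour by releasing and quenching palladium hydride. Because one catalyst controls both events, the minor enantiomer of 7 should be diverted largely into the separable meso cis isomer, which should raise the enantiomeric purity of 8.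

Step 5
Reactants: 8 (2S,5S)-2,5-bis[4-(benzyloxy)-3,5-dimethoxyphenyl]-2,5-dihydrofuran
Product: 9 dimethyl (2S,3R,4S,5S)-2,5-bis[4-(benzyloxy)-3,5-dimethoxyphenyl]oxolane-3,4-dicarboxylate (esters cis to each other; the C3 ester cis to the C2 aryl, the C4 ester trans to the C5 aryl)
Conditions: PdCl2 (10 mol %), CuCl2 (2.2 equiv), NaOAc (2.2 equiv), CO (3 atm), MeOH–THF, 25 °C
Reagents that add atoms: carbon monoxide, [C-]#[O+]; methanol, CO
Why: Stille–James-type oxidative bis-alkoxycarbonylation, in which a methoxycarbonyl–palladium species adds syn across C3=C4, CO inserts into the alkyl–palladium bond and methanolysis releases the diester while CuCl2 returns zerovalent palladium to divalent palladium; the new C3 and C4 centres are set cis by the syn addition, and since the two alkene faces of 8 are interchanged by its twofold axis, a single diastereomer should result.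

Step 6
Reactants: 9 dimethyl (2S,3R,4S,5S)-2,5-bis[4-(benzyloxy)-3,5-dimethoxyphenyl]oxolane-3,4-dicarboxylate
Product: 10 dimethyl (2S,3S,4S,5S)-2,5-bis[4-(benzyloxy)-3,5-dimethoxyphenyl]oxolane-3,4-dicarboxylate (all-trans)
Conditions: NaOMe (0.3 equiv), MeOH–THF, 50 °C
Reagents that add atoms: none
Why: Thermodynamic epimerisation through the ester enolate inverts C3, whose ester is cis to both the C2 aryl and the C4 ester, to give the all-trans diester, while ring opening by β-alkoxide loss is the reverse of a 5-endo-trig closure and should be slow.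

Step 7
Reactants: 10 dimethyl (2S,3S,4S,5S)-2,5-bis[4-(benzyloxy)-3,5-dimethoxyphenyl]oxolane-3,4-dicarboxylate
Product: 11 [(2S,3R,4R,5S)-2,5-bis[4-(benzyloxy)-3,5-dimethoxyphenyl]oxolane-3,4-diyl]dimethanol
Conditions: LiAlH4, THF, 0 °C to rt; H2O, aq. NaOH work-up
Reagents that add atoms: none
Why: Hydride reduction of both esters to primary alcohols with no change at any stereocentre; the C3/C4 descriptors change from S to R only because the CIP priorities change.

Step 8
Reactants: 11 [(2S,3R,4R,5S)-2,5-bis[4-(benzyloxy)-3,5-dimethoxyphenyl]oxolane-3,4-diyl]dimethanol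
Product: 12 huazhongilexin, 4,4'-[(2S,3R,4R,5S)-3,4-bis(hydroxymethyl)oxolane-2,5-diyl]bis(2,6-dimethoxyphenol)
Conditions: H2 (1 atm), Pd/C (10 wt % palladium on carbon), EtOAc–MeOH, rt
Reagents that add atoms: none
Why: Catalytic hydrogenolysis cleaves aryl benzyl ethers faster than the benzylic C–O bonds of the oxolane ring under neutral conditions at ambient pressure, so both phenols should be freed with the ring intact if the reaction is stopped at full debenzylation.

**Compound list**

1 | syringaldehyde (4-hydroxy-3,5-dimethoxybenzaldehyde) | COc1cc(C=O)cc(OC)c1O | starting material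
2 | 4-(benzyloxy)-3,5-dimethoxybenzaldehyde | COc1cc(C=O)cc(OC)c1OCc1ccccc1 | intermediate
3 | 4-(benzyloxy)-3,5-dimethoxyphenyl formate | COc1cc(OC=O)cc(OC)c1OCc1ccccc1 | intermediate (not isolated)
4 | 4-(benzyloxy)-3,5-dimethoxyphenol | COc1cc(O)cc(OC)c1OCc1ccccc1 | intermediate
5 | 4-(benzyloxy)-3,5-dimethoxyphenyl trifluoromethanesulfonate | COc1cc(OS(=O)(=O)C(F)(F)F)cc(OC)c1OCc1ccccc1 | intermediate
6 | 2,3-dihydrofuran | C1=COCC1 | starting material
7 | (2S)-2-[4-(benzyloxy)-3,5-dimethoxyphenyl]-2,3-dihydrofuran | COc1cc([C@@H]2CC=CO2)cc(OC)c1OCc1ccccc1 | intermediate (not isolated)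
8 | (2S,5S)-2,5-bis[4-(benzyloxy)-3,5-dimethoxyphenyl]-2,5-dihydrofuran (trans) | COc1cc([C@H]2O[C@H](c3cc(OC)c(OCc4ccccc4)c(OC)c3)C=C2)cc(OC)c1OCc1ccccc1 | intermediate
9 | dimethyl (2S,3R,4S,5S)-2,5-bis[4-(benzyloxy)-3,5-dimethoxyphenyl]oxolane-3,4-dicarboxylate (3,4-cis) | COc1cc([C@H]2O[C@H](c3cc(OC)c(OCc4ccccc4)c(OC)c3)[C@@H](C(=O)OC)[C@H]2C(=O)OC)cc(OC)c1OCc1ccccc1 | intermediate
10 | dimethyl (2S,3S,4S,5S)-2,5-bis[4-(benzyloxy)-3,5-dimethoxyphenyl]oxolane-3,4-dicarboxylate (all-trans) | COc1cc([C@H]2O[C@H](c3cc(OC)c(OCc4ccccc4)c(OC)c3)[C@@H](C(=O)OC)[C@@H]2C(=O)OC)cc(OC)c1OCc1ccccc1 | intermediate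
11 | [(2S,3R,4R,5S)-2,5-bis[4-(benzyloxy)-3,5-dimethoxyphenyl]oxolane-3,4-diyl]dimethanol | COc1cc([C@H]2O[C@H](c3cc(OC)c(OCc4ccccc4)c(OC)c3)[C@@H](CO)[C@@H]2CO)cc(OC)c1OCc1ccccc1 | intermediate
12 | huazhongilexin, 4,4'-[(2S,3R,4R,5S)-3,4-bis(hydroxymethyl)oxolane-2,5-diyl]bis(2,6-dimethoxyphenol) | COc1cc([C@H]2O[C@H](c3cc(OC)c(O)c(OC)c3)[C@@H](CO)[C@@H]2CO)cc(OC)c1O | target

**Step count**

Total steps: 8. Longest linear sequence: 8 steps (1 to 12); 2,3-dihydrofuran 6 enters at step 4 as bought.

**Steps most likely to fail**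

Step 4 (key step). The electron-rich triflate may add oxidatively so slowly that the sequence stalls after the first arylation. Palladium hydride may also walk on past the 2,5-dihydrofuran stage, moving the alkene into conjugation with an aryl group and erasing a stereocentre, or face selectivity may be too low. The fallback sets out from aldehyde 2 and returns at 8; it sets the two aryl-bearing centres by iridium-catalysed allylic substitution and forms the alkene by ring-closing metathesis. Horner–Wadsworth–Emmons olefination of 2 with triethyl phosphonoacetate (NaH, THF) should give ethyl (2E)-3-[4-(benzyloxy)-3,5-dimethoxyphenyl]prop-2-enoate F1. DIBAL-H (CH2Cl2, −78 °C) should reduce it to (2E)-3-[4-(benzyloxy)-3,5-dimethoxyphenyl]prop-2-en-1-ol F2, and methyl chloroformate with pyridine should give methyl (2E)-3-[4-(benzyloxy)-3,5-dimethoxyphenyl]prop-2-en-1-yl carbonate F3. Asymmetric allylic hydroxylation of F3 ([Ir(cod)Cl]2, a chiral phosphoramidite ligand, KHCO3 as hydroxide equivalent) should give the branched alcohol (1S)-1-[4-(benzyloxy)-3,5-dimethoxyphenyl]prop-2-en-1-ol F4. Its copper alkoxide (n-BuLi, CuI) would be allylated by a second portion of F3 under the same iridium catalyst to give bis[(1S)-1-[4-(benzyloxy)-3,5-dimethoxyphenyl]prop-2-en-1-yl] ether F5, with the new centre under catalyst control. Ring-closing metathesis of F5 with second-generation Grubbs catalyst, RuCl2(=CHPh)(H2IMes)(PCy3), in CH2Cl2 should then give 8.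

Step 5. Insertion of the hindered, doubly flanked alkene may be slow; the alkylpalladium intermediate may undergo β-hydride elimination before CO insertion; and the doubly benzylic allylic ether may ionise or be oxidised towards the furan in the oxidising chloride medium. The fallback sets out from 8 and returns at 11, bringing in the two carbons one at a time. Rhodium-catalysed hydroformylation (Rh(acac)(CO)2, tris(2,4-di-tert-butylphenyl) phosphite, CO/H2, toluene, 60 °C) should give (2S,5S)-2,5-bis[4-(benzyloxy)-3,5-dimethoxyphenyl]oxolane-3-carbaldehyde F6 as C3 epimers. α-Selenenylation through the morpholine enamine (PhSeCl, THF, −78 °C, then hydrolysis) should give 2,5-trans-2,5-bis[4-(benzyloxy)-3,5-dimethoxyphenyl]-3-(phenylselanyl)oxolane-3-carbaldehyde F7. Oxidation with NaIO4 and syn elimination of the selenoxide away from the ring oxygen should give 2,5-trans-2,5-bis[4-(benzyloxy)-3,5-dimethoxyphenyl]-2,5-dihydrofuran-3-carbaldehyde F8. Conjugate addition of (CH2=CH)2CuLi with TMSCl (THF, −78 °C), anti to the C5 aryl group, followed by DBU equilibration of the aldehyde centre, should give all-trans 2,5-bis[4-(benzyloxy)-3,5-dimethoxyphenyl]-4-vinyloxolane-3-carbaldehyde F9. Lemieux–Johnson cleavage (OsO4 cat., NaIO4, 2,6-lutidine, dioxane–water) should give (2S,3S,4S,5S)-2,5-bis[4-(benzyloxy)-3,5-dimethoxyphenyl]oxolane-3,4-dicarbaldehyde F10, and NaBH4 in MeOH should reduce it to 11.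

Step 6. Equilibration may stop short of the all-trans isomer, or the ester enolate may open the ring by loss of the β-alkoxide and re-close with scrambling at the aryl-bearing carbon. The fallback sets out from 9 and returns at 11, moving the epimerisation to the aldehyde oxidation level, where much milder base suffices. LiAlH4 in THF should reduce 9 to the 3,4-cis diol [(2S,3S,4R,5S)-2,5-bis[4-(benzyloxy)-3,5-dimethoxyphenyl]oxolane-3,4-diyl]dimethanol F11. Swern oxidation ((COCl)2, DMSO, Et3N, CH2Cl2, −78 °C) should give the 3,4-cis dialdehyde (2S,3R,4S,5S)-2,5-bis[4-(benzyloxy)-3,5-dimethoxyphenyl]oxolane-3,4-dicarbaldehyde F12, which would not be isolated. On warming with excess Et3N or DBU it should equilibrate to the all-trans dialdehyde (2S,3S,4S,5S)-2,5-bis[4-(benzyloxy)-3,5-dimethoxyphenyl]oxolane-3,4-dicarbaldehyde F13, the same compound that the fallback for step 5 passes through. NaBH4 in MeOH should then give 11.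

**Further compounds**

F1 | step 4 | ethyl (2E)-3-[4-(benzyloxy)-3,5-dimethoxyphenyl]prop-2-enoate | CCOC(=O)/C=C/c1cc(OC)c(OCc2ccccc2)c(OC)c1
F2 | step 4 | (2E)-3-[4-(benzyloxy)-3,5-dimethoxyphenyl]prop-2-en-1-ol | OC/C=C/c1cc(OC)c(OCc2ccccc2)c(OC)c1
F3 | step 4 | methyl (2E)-3-[4-(benzyloxy)-3,5-dimethoxyphenyl]prop-2-en-1-yl carbonate | COC(=O)OC/C=C/c1cc(OC)c(OCc2ccccc2)c(OC)c1
F4 | step 4 | (1S)-1-[4-(benzyloxy)-3,5-dimethoxyphenyl]prop-2-en-1-ol | C=C[C@@H](c1cc(OC)c(OCc2ccccc2)c(OC)c1)O
F5 | step 4 | bis[(1S)-1-[4-(benzyloxy)-3,5-dimethoxyphenyl]prop-2-en-1-yl] ether | C=C[C@@H](c1cc(OC)c(OCc2ccccc2)c(OC)c1)O[C@H](c1cc(OC)c(OCc2ccccc2)c(OC)c1)C=C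
F6 | step 5 | (2S,5S)-2,5-bis[4-(benzyloxy)-3,5-dimethoxyphenyl]oxolane-3-carbaldehyde (C3 epimers) | COc1cc([C@H]2O[C@H](c3cc(OC)c(OCc4ccccc4)c(OC)c3)CC2C=O)cc(OC)c1OCc1ccccc1
F7 | step 5 | 2,5-trans-2,5-bis[4-(benzyloxy)-3,5-dimethoxyphenyl]-3-(phenylselanyl)oxolane-3-carbaldehyde (C3 epimers; aryl-bearing centres as in 8) | COc1cc([C@H]2O[C@H](c3cc(OC)c(OCc4ccccc4)c(OC)c3)CC2(C=O)[Se]c2ccccc2)cc(OC)c1OCc1ccccc1
F8 | step 5 | 2,5-trans-2,5-bis[4-(benzyloxy)-3,5-dimethoxyphenyl]-2,5-dihydrofuran-3-carbaldehyde (aryl-bearing centres as in 8) | COc1cc([C@H]2O[C@H](c3cc(OC)c(OCc4ccccc4)c(OC)c3)C=C2C=O)cc(OC)c1OCc1ccccc1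
F9 | step 5 | all-trans 2,5-bis[4-(benzyloxy)-3,5-dimethoxyphenyl]-4-vinyloxolane-3-carbaldehyde | COc1cc([C@H]2O[C@H](c3cc(OC)c(OCc4ccccc4)c(OC)c3)[C@@H](C=C)[C@@H]2C=O)cc(OC)c1OCc1ccccc1
F10 | step 5 | (2S,3S,4S,5S)-2,5-bis[4-(benzyloxy)-3,5-dimethoxyphenyl]oxolane-3,4-dicarbaldehyde (all-trans) | COc1cc([C@H]2O[C@H](c3cc(OC)c(OCc4ccccc4)c(OC)c3)[C@@H](C=O)[C@@H]2C=O)cc(OC)c1OCc1ccccc1
F11 | step 6 | [(2S,3S,4R,5S)-2,5-bis[4-(benzyloxy)-3,5-dimethoxyphenyl]oxolane-3,4-diyl]dimethanol (3,4-cis) | COc1cc([C@H]2O[C@H](c3cc(OC)c(OCc4ccccc4)c(OC)c3)[C@@H](CO)[C@H]2CO)cc(OC)c1OCc1ccccc1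
F12 | step 6 | (2S,3R,4S,5S)-2,5-bis[4-(benzyloxy)-3,5-dimethoxyphenyl]oxolane-3,4-dicarbaldehyde (3,4-cis) | COc1cc([C@H]2O[C@H](c3cc(OC)c(OCc4ccccc4)c(OC)c3)[C@@H](C=O)[C@H]2C=O)cc(OC)c1OCc1ccccc1
F13 | step 6 | (2S,3S,4S,5S)-2,5-bis[4-(benzyloxy)-3,5-dimethoxyphenyl]oxolane-3,4-dicarbaldehyde (all-trans) | COc1cc([C@H]2O[C@H](c3cc(OC)c(OCc4ccccc4)c(OC)c3)[C@@H](C=O)[C@@H]2C=O)cc(OC)c1OCc1ccccc1
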